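**Plan**

- Numbering used throughout (bicyclo[3.3.1]nonane): C1 = C(OH) bridgehead, C2 = CH2, C3 = CH–N, C4 = CH–OH, C5 = CH bridgehead, C6 = CH–OMe, C7/C8 = epoxide, C9 = C=O. Ring A = C1-C2-C3-C4-C5-C9, ring B = C1-C9-C5-C6-C7-C8; exo = pointing away from the other three-carbon bridge.
- Retrosynthesis: cut the amide C–N bond, the epoxide oxygen and the C9 carbonyl (back to a C9 alcohol). Then cut ring A at C3–C4 together with a temporary N–CH2–O4 bridge: the cis, exo 1,2-amino alcohol (N on C3, O on C4) of ring A is the retron of an oxazolidine formed by (3+2) addition of an azomethine ylide centred on C3 to a C4 aldehyde. This is possible because the C2 arm on C1 and the C4 arm on C5 are cis-1,3 on ring B. Last, cut C5–C4, O–CH3 and C9–O back to a p-quinol.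
- Forward: phenol → p-quinol → ring B (C9–O by desymmetrizing oxa-Michael, C4 by enolate alkylation, C6–OMe by Luche reduction and methylation) → ring A and the oxazolidine in one cycloaddition → amino triol → amide (chain joined) → epoxide → C9 ketone.
- Stereochemistry: C1/C9 from a chiral phosphoric acid catalysed desymmetrization; C5 and C6 by substrate control (all-trans ring B); C3 and C4 from the ring constraints of the cycloaddition; epoxide by exo, hydroxyl-guided delivery; the auxiliary C9 centre is erased in the last step.

Key step: step 8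

Assumption: the enantiomer of the phosphoric acid in step 2 is the one that gives 3 as drawn. The acetal carbon of 3–11 is drawn with methyl exo; its configuration is irrelevant because the acetal is removed in step 9.

**Route**

Step 1
Reactants: 1 2-(4-hydroxyphenyl)acetonitrile
Product: 2 2-(1-hydroxy-4-oxocyclohexa-2,5-dien-1-yl)acetonitrile
Conditions: PhI(OAc)2, MeCN/H2O 4:1, 0 °C
Reagents that add atoms: water (O)
Why: Oxidative dearomatization of a para-alkylphenol with water as the nucleophile at the para carbon should give the prochiral p-quinol, whose two enone arms are enantiotopic; no stereocenter is formed.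

Step 2
Reactants: 2 p-quinol
Product: 3 cis-fused dioxolane enone, 2-[2-methyl-6-oxo-7,7a-dihydro-1,3-benzodioxol-3a(6H)-yl]acetonitrile (O1 and O9 on the face opposite the cyanomethyl group, acetal methyl exo)
Conditions: MeCHO (5 equiv), (R)-3,3'-bis(2,4,6-triisopropylphenyl)-1,1'-binaphthyl-2,2'-diyl hydrogen phosphate (5 mol%), ClCH2CH2Cl, 40 °C
Reagents that add atoms: acetaldehyde (CC=O)
Why: Hemiacetalization followed by intramolecular oxa-Michael addition (acetalization/oxa-Michael desymmetrization of a p-quinol): the five-membered tether can only deliver O9 cis to O1, and the chiral acid selects one of the two enone arms, which fixes C1 and C9 together.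

Step 3
Reactants: 3 dioxolane enone
Product: 4 [3a-(cyanomethyl)-2-methyl-6-oxo-3a,6,7,7a-tetrahydro-1,3-benzodioxol-7-yl]methyl pivalate (CH2OPiv on C5 trans to O9, cis to the cyanomethyl group)
Conditions: LiN(SiMe3)2, THF, −78 °C; ICH2OC(O)t-Bu, DMPU, −78 → −40 °C
Reagents that add atoms: iodomethyl pivalate (CC(C)(C)C(=O)OCI)
Why: SN2 alkylation of the kinetic cross-conjugated lithium enolate at C5; attack anti to the C9–O bond on the convex face puts C4 trans to O9, which is also the equatorial, thermodynamically preferred position of this epimerizable centre.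

Step 4
Reactants: 4 keto pivalate
Product: 5 allylic alcohol, [3a-(cyanomethyl)-6-hydroxy-2-methyl-3a,6,7,7a-tetrahydro-1,3-benzodioxol-7-yl]methyl pivalate (C6–OH trans to CH2OPiv, cis to O9 and O1)
Conditions: NaBH4, CeCl3·7H2O, MeOH, −78 °C
Reagents that add atoms: none
Why: Luche 1,2-reduction; axial hydride delivery to the half-chair that carries C4 and O9 equatorial should give the equatorial allylic alcohol trans to the C5 substituent, which is the C6 configuration of the target.

Step 5
Reactants: 5 allylic alcohol
Product: 6 methyl ether, [3a-(cyanomethyl)-6-methoxy-2-methyl-3a,6,7,7a-tetrahydro-1,3-benzodioxol-7-yl]methyl pivalate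
Conditions: MeI, Ag2O, 4 Å molecular sieves, Et2O, 23 °C, dark
Reagents that add atoms: iodomethane (CI)
Why: Purdie methylation of the only free hydroxyl under non-basic conditions avoids pivaloyl migration and β-elimination; no stereocenter is touched.

Step 6
Reactants: 6 methyl ether
Product: 7 hydroxy aldehyde, 2-[7-(hydroxymethyl)-6-methoxy-2-methyl-7,7a-dihydro-1,3-benzodioxol-3a(6H)-yl]acetaldehyde
Conditions: i-Bu2AlH (4 equiv), CH2Cl2, −78 → −40 °C; aq. KNaC4H4O6
Reagents that add atoms: water (O)
Why: i-Bu2AlH reduces the nitrile to the N-aluminoimine (hydrolysed on work-up to the C3 aldehyde) and cleaves the pivalate to the C4 primary alcohol in one operation, which leaves C3 as an aldehyde and C4 as an alcohol for the next step.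

Step 7
Reactants: 7 hydroxy aldehyde
Product: 9 N-(trimethylsilylmethyl)imino aldehyde of ring B (C3 imine and C4 formyl group), via hydroxy imine 8 (not isolated)
Conditions: Me3SiCH2NH2 (1.05 equiv), MgSO4, CH2Cl2, 0 °C; then pyridine, Dess–Martin periodinane [1,1,1-triacetoxy-1,2-benziodoxol-3(1H)-one], 0 → 23 °C; filtered, evaporated, used at once
Reagents that add atoms: (trimethylsilyl)methanamine (C[Si](C)(C)CN)
Why: Imine condensation occurs at the only aldehyde present, so nitrogen is placed on C3 without ambiguity; buffered Dess–Martin oxidation then unmasks the C4 aldehyde under non-aqueous conditions that should leave the imine intact, with C5 in its thermodynamic configuration.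

Step 8
Reactants: 9 imino aldehyde
Product: 11 oxazolidine-bridged bicyclo[3.3.1]non-7-ene cycloadduct (N3 and O4 joined by CH2; 1,9-O-ethylidene acetal kept), via azomethine ylide 10 (not isolated)
Conditions: H2O (2 equiv), DMPU, 23 °C, 5 mM
Reagents that add atoms: none
Why: Proposed new method: water-induced desilylation of the N-(trimethylsilylmethyl)iminium of 9 gives the N-unsubstituted azomethine ylide 10, whose C3 terminus lies 1,3-diaxial to the C5 formyl group on ring B and adds across C4=O in a concerted (3+2) cycloaddition that forms C3–C4 and O4–CH2 at once; the closest known reaction types are the intermolecular cycloaddition of nonstabilized azomethine ylides (from N-silylmethyl imines or decarboxylative condensation) with aldehydes to give oxazolidines and the intramolecular azomethine ylide–alkene cycloaddition. Ring A closes as the six-membered carbocycle of a fused 6/5 adduct through the four-atom tether C2-C1-C9-C5 (the reverse regiochemistry would need a bridged eight-membered ring), and the oxazolidine closes by O4–CH2 bonding as the second bond of the same cycloaddition. At C3 the nitrogen must be exo, because an endo C–N bond would point into ring B at C7; at C4 the one-carbon N–CH2–O bridge allows only a cis- or trans-fused oxazolidine, and the flattened wing of the forming bicyclo[3.3.1]nonane accommodates the small C3–C4 torsion of the cis-fused ring but not the wide torsion of the trans-fused one, so O4 should be delivered axial and cis to N as in the target. C5 is epimerizable in 9, but only the epimer with the formyl group cis to the C1 side chain can reach the ylide, and this is the all-trans ring B isomer already favoured. The step needs the ylide to be trapped faster than it is protonated or than the imine tautomerizes to an enamine, which the neutral medium, high dilution and the enforced proximity of the two axial arms should secure.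

Step 9
Reactants: 11 cycloadduct
Product: 12 3-amino-6-methoxybicyclo[3.3.1]non-7-ene-1,4,9-triol (3-NH2 and 4-OH cis and exo, 6-OMe exo, 9-OH cis to 1-OH on the ring B side)
Conditions: sulfonic acid ion-exchange resin (H+ form), THF/H2O, 50 °C; resin washed; amine released with 2 M NH3 in MeOH
Reagents that add atoms: none
Why: Acid hydrolysis of the N,O-acetal and of the ethylidene acetal on a resin that holds the ammonium salt while formaldehyde and acetaldehyde are washed away; no stereocenter changes, and the bridgehead position of C1 disfavours ionisation.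

Step 10
Reactants: 12 amino triol; 13 (E)-dodec-2-enoic acid
Product: 14 (E)-N-[1,4,9-trihydroxy-6-methoxybicyclo[3.3.1]non-7-en-3-yl]dodec-2-enamide
Conditions: i-PrN=C=N-i-Pr, 1-hydroxybenzotriazole, DMF, 0 → 23 °C
Reagents that add atoms: none
Why: Carbodiimide/hydroxybenzotriazole amide coupling should be selective for the primary amine over the three hydroxyl groups; the (E)-alkene geometry comes from 13.

Step 11
Reactants: 14 amide
Product: 15 7,8-epoxide of 14 (epoxide exo, cis to 6-OMe and on the face of 1-OH and 9-OH)
Conditions: 3-chloroperoxybenzoic acid, CH2Cl2, 0 °C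
Reagents that add atoms: 3-chloroperoxybenzoic acid (OOC(=O)c1cccc(Cl)c1)
Why: Prilezhaev epoxidation with Henbest-type hydroxyl guidance should attack the only electron-rich alkene from the exo face of ring B, which is the face of the C9 and C1 hydroxyls and is remote from ring A; the conjugated amide alkene is too electron-poor to react.

Step 12
Reactants: 15 epoxy triol
Product: 17 target CNP0137540.1, via 1,9-O-dibutylstannylene acetal 16 (not isolated)
Conditions: Bu2SnO, MeOH, 65 °C; evaporated; NBS, CHCl3, 23 °C
Reagents that add atoms: none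
Why: Stannylene acetal oxidation: Bu2SnO should engage the cis-1,2-diol (C1–OH/C9–OH) as a five-membered stannylene, and brominolysis with NBS oxidises its only carbinol C–H (C9) to the ketone, leaving the isolated C4 alcohol untouched and erasing the auxiliary C9 stereocenter.

**Compound list**

1 | 2-(4-hydroxyphenyl)acetonitrile | N#CCc1ccc(O)cc1 | starting material
2 | 2-(1-hydroxy-4-oxocyclohexa-2,5-dien-1-yl)acetonitrile | N#CCC1(O)C=CC(=O)C=C1 | intermediate
3 | cis-fused dioxolane enone, 2-[2-methyl-6-oxo-7,7a-dihydro-1,3-benzodioxol-3a(6H)-yl]acetonitrile | N#CC[C@@]12O[C@@H](C)O[C@@H]1CC(=O)C=C2 | intermediate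
4 | [3a-(cyanomethyl)-2-methyl-6-oxo-3a,6,7,7a-tetrahydro-1,3-benzodioxol-7-yl]methyl pivalate | N#CC[C@@]12O[C@@H](C)O[C@@H]1[C@@H](COC(=O)C(C)(C)C)C(=O)C=C2 | intermediate
5 | [3a-(cyanomethyl)-6-hydroxy-2-methyl-3a,6,7,7a-tetrahydro-1,3-benzodioxol-7-yl]methyl pivalate | N#CC[C@@]12O[C@@H](C)O[C@@H]1[C@@H](COC(=O)C(C)(C)C)[C@H](O)C=C2 | intermediate
6 | [3a-(cyanomethyl)-6-methoxy-2-methyl-3a,6,7,7a-tetrahydro-1,3-benzodioxol-7-yl]methyl pivalate | N#CC[C@@]12O[C@@H](C)O[C@@H]1[C@@H](COC(=O)C(C)(C)C)[C@H](OC)C=C2 | intermediate
7 | 2-[7-(hydroxymethyl)-6-methoxy-2-methyl-7,7a-dihydro-1,3-benzodioxol-3a(6H)-yl]acetaldehyde | O=CC[C@@]12O[C@@H](C)O[C@@H]1[C@@H](CO)[C@H](OC)C=C2 | intermediate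
8 | (E)-N-(trimethylsilylmethyl)imine of 7 (not isolated) | C[Si](C)(C)C/N=C/C[C@@]12O[C@@H](C)O[C@@H]1[C@@H](CO)[C@H](OC)C=C2 | intermediate
9 | imino aldehyde (C3 N-silylmethyl imine, C4 formyl) | C[Si](C)(C)C/N=C/C[C@@]12O[C@@H](C)O[C@@H]1[C@@H](C=O)[C@H](OC)C=C2 | intermediate
10 | N-unsubstituted azomethine ylide of 9 (not isolated) | [CH2-][NH+]=CC[C@@]12O[C@@H](C)O[C@@H]1[C@@H](C=O)[C@H](OC)C=C2 | intermediate
11 | cycloadduct: 3,4-cis-fused oxazolidine (N3–CH2–O4) on the 6-methoxybicyclo[3.3.1]non-7-ene core, 1,9-O-ethylidene acetal | C1N[C@H]2C[C@@]34O[C@@H](C)O[C@@H]3[C@@H]([C@H]2O1)[C@H](OC)C=C4 | intermediate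
12 | 3-amino-6-methoxybicyclo[3.3.1]non-7-ene-1,4,9-triol | N[C@H]1C[C@@]2(O)[C@H](O)[C@@H]([C@H]1O)[C@H](OC)C=C2 | intermediate
13 | (E)-dodec-2-enoic acid | CCCCCCCCC/C=C/C(=O)O | starting material
14 | (E)-N-[1,4,9-trihydroxy-6-methoxybicyclo[3.3.1]non-7-en-3-yl]dodec-2-enamide | CCCCCCCCC/C=C/C(=O)N[C@H]1C[C@@]2(O)[C@H](O)[C@@H]([C@H]1O)[C@H](OC)C=C2 | intermediate
15 | exo-7,8-epoxide of 14 | CCCCCCCCC/C=C/C(=O)N[C@H]1C[C@@]2(O)[C@H](O)[C@@H]([C@H]1O)[C@H](OC)[C@@H]1O[C@@H]12 | intermediate
16 | 1,9-O-dibutylstannylene acetal of 15 (not isolated) | CCCCCCCCC/C=C/C(=O)N[C@H]1C[C@@]23O[Sn](CCCC)(CCCC)O[C@@H]2[C@@H]([C@H]1O)[C@H](OC)[C@@H]1O[C@@H]13 | intermediate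
17 | CNP0137540.1 | CCCCCCCCC/C=C/C(=O)N[C@H]1C[C@@]2(O)C(=O)[C@@H]([C@H]1O)[C@H](OC)[C@@H]1O[C@@H]12 | target

**Totals**

Total step count: 12. Longest linear sequence: 12 steps (from 1; 13 is purchased).

**Steps most likely to fail**

1. Step 8 (Proposed new method). What may go wrong: the ylide is protonated instead of trapped; the imine tautomerizes to the enamine, which undergoes aldol reaction at C4; methanol is lost by β-elimination from the β-methoxy aldehyde; or the cis-1,3-diaxial conformer of ring B is too costly to reach. Fallback (sets out from 7, returns at 12), using the known reductive ketyl–oxime ether cyclization and a Mitsunobu inversion: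
   - Condensation of 7 with O-benzylhydroxylamine should give the O-benzyl oxime F1.
   - Dess–Martin oxidation should give the oxime aldehyde F2.
   - SmI2 in THF/t-BuOH at −78 °C should close ring A to the N-benzyloxyamino alcohol F3, with nitrogen exo but the C4 hydroxyl expected equatorial (trans to N).
   - Mitsunobu inversion (PPh3, diisopropyl azodicarboxylate, 4-nitrobenzoic acid) should give the axial 4-nitrobenzoate F4.
   - K2CO3 in MeOH should give the cis N-benzyloxyamino alcohol F5.
   - Zn in AcOH (N–O cleavage) and then the acidic resin treatment of step 9 should give 12.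

2. Step 12. What may go wrong: loss of site selectivity in the oxidation (attack at the C4 alcohol or glycol cleavage) or epoxide opening while the stannylene is formed. Fallback (sets out from 15, returns at 17), a protecting-group detour:
   - Et3SiOTf and 2,6-lutidine at −78 °C should silylate the more accessible exo C4 hydroxyl to give the 4-O-triethylsilyl ether F6.
   - Dess–Martin oxidation of the only remaining secondary alcohol should give the C9 ketone F7.
   - AcOH/THF/H2O should remove the silyl group to give 17.

3. Step 3. What may go wrong: β-elimination of pivalate from the enolate of the product, retro-oxa-Michael opening of the dioxolane, or O-alkylation. Fallback (sets out from 3, returns at 4), a Lewis acid aldol instead of a basic alkylation: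
   - Me3SiOTf and Et3N should give the trimethylsilyl dienol ether F8.
   - Yb(OTf)3-catalysed hydroxymethylation with aqueous formaldehyde should give the β-hydroxy ketone F9.
   - t-BuCOCl and pyridine should give 4.

**Further compounds**

F1 | step 8 | (E)-O-benzyl oxime of 7 | c1ccccc1CO/N=C/C[C@@]12O[C@@H](C)O[C@@H]1[C@@H](CO)[C@H](OC)C=C2
F2 | step 8 | O-benzyl oxime aldehyde (C4 formyl) | c1ccccc1CO/N=C/C[C@@]12O[C@@H](C)O[C@@H]1[C@@H](C=O)[C@H](OC)C=C2
F3 | step 8 | 3-(benzyloxyamino) bicyclic alcohol, C4–OH trans to N, 1,9-O-ethylidene acetal | c1ccccc1CON[C@H]1C[C@@]23O[C@@H](C)O[C@@H]2[C@@H]([C@@H]1O)[C@H](OC)C=C3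
F4 | step 8 | 4-nitrobenzoate of the C4-inverted alcohol | c1ccccc1CON[C@H]1C[C@@]23O[C@@H](C)O[C@@H]2[C@@H]([C@H]1OC(=O)c1ccc(cc1)[N+](=O)[O-])[C@H](OC)C=C3
F5 | step 8 | 3-(benzyloxyamino) bicyclic alcohol, C4–OH cis to N, 1,9-O-ethylidene acetal | c1ccccc1CON[C@H]1C[C@@]23O[C@@H](C)O[C@@H]2[C@@H]([C@H]1O)[C@H](OC)C=C3
F6 | step 12 | 4-O-triethylsilyl ether of 15 | CCCCCCCCC/C=C/C(=O)N[C@H]1C[C@@]2(O)[C@H](O)[C@@H]([C@H]1O[Si](CC)(CC)CC)[C@H](OC)[C@@H]1O[C@@H]12
F7 | step 12 | 4-O-triethylsilyl ether of 17 | CCCCCCCCC/C=C/C(=O)N[C@H]1C[C@@]2(O)C(=O)[C@@H]([C@H]1O[Si](CC)(CC)CC)[C@H](OC)[C@@H]1O[C@@H]12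
F8 | step 3 | trimethylsilyl dienol ether of 3 | N#CC[C@@]12O[C@@H](C)O[C@@H]1C=C(O[Si](C)(C)C)C=C2
F9 | step 3 | C5-hydroxymethyl ketone | N#CC[C@@]12O[C@@H](C)O[C@@H]1[C@@H](CO)C(=O)C=C2
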